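**Plan**

- Ring B is numbered C1' (ether carbon), C2' (OH), C3', C4' (CH3), C5', C6' (CHO). After the protecting groups are removed, the first retrosynthetic cut is C5'–C6', which unfolds ring B into an open chain.
- Enabling feature: ring B is a meta-cresol whose C2'–C3'–C4'(CH3)–C5' segment is a 3-methylbut-2-enoyl group and whose C6' plus the formyl carbon is a dimethoxyacetyl group. Both acyl groups sit on an sp3 C1' that already bears the ether oxygen, so the ring maps onto a 2-aryloxy-1,3-diketone.
- Further cuts: the C1'–O bond (SN2 of the ring A phenoxide on a 2-chloro-1,3-diketone), the C1'–C6' bond (Claisen acylation of mesityl oxide), and on ring A the benzylic C–C bond (methallylboration) and the aryl–CHO bond (ortho-formylation).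
- Forward: ring A is bought as the acetonide of 2,6-dihydroxybenzoic acid and elaborated in six steps. The C7 diketone is made in two steps, the two parts are joined at oxygen, ring B is closed and aromatised, and two deprotections finish.
- Stereochemistry: the single stereocentre (S, benzylic carbinol) comes from a chiral-phosphoric-acid-catalysed methallylboration of the ring A aldehyde and is carried as a silyl ether. C1' is sp3 only in passing and ends as an arene carbon.

Key step: step 10

Assumptions:
- Compound 1 is bought (a catalogue compound).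
- The aryloxy diketone of step 9 is carried as a mixture of C1' epimers and enol forms, which all converge in step 10, so its SMILES has no descriptor at C1'. The two transient ring B intermediates of step 10 are written the same way.
- TRIP is 3,3'-bis(2,4,6-triisopropylphenyl)-1,1'-binaphthyl-2,2'-diyl hydrogen phosphate. The sense of induction in step 3 is taken from the behaviour of simple aryl aldehydes and should be confirmed on the product by Mosher ester analysis.

**Route**

Step 1
Reactants: 1 5-hydroxy-2,2-dimethyl-4H-1,3-benzodioxin-4-one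
Product: 3 5-hydroxy-2,2-dimethyl-4-oxo-4H-1,3-benzodioxine-6-carbaldehyde, via hydroxymethyl phenol 2 (not isolated)
Conditions: MgCl2, Et3N, (CH2O)n, MeCN, reflux; then 1 M aq. HCl
Reagents that add atoms: paraformaldehyde (reacts as formaldehyde), C=O
Why: Casnati–Skattebøl ortho-formylation, in which the chloromagnesium phenoxide (ArOMgCl) hydroxymethylates only the free ortho carbon C6 (also para to the ring ether oxygen) and a second formaldehyde oxidises the benzylic alkoxide by hydride transfer, so the formyl group should land where the ring A side chain is needed.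

Step 2
Reactants: 3 5-hydroxy-2,2-dimethyl-4-oxo-4H-1,3-benzodioxine-6-carbaldehyde
Product: 4 5-methoxy-2,2-dimethyl-4-oxo-4H-1,3-benzodioxine-6-carbaldehyde
Conditions: MeI, K2CO3, DMF, rt
Reagents that add atoms: iodomethane, CI
Why: Williamson O-methylation of the acidic, doubly hydrogen-bonded phenol, to which the acetonide lactone is inert under anhydrous carbonate.

Step 3
Reactants: 4 5-methoxy-2,2-dimethyl-4-oxo-4H-1,3-benzodioxine-6-carbaldehyde; 5 2-methylallyl pinacol boronate [4,4,5,5-tetramethyl-2-(2-methylprop-2-en-1-yl)-1,3,2-dioxaborolane]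
Product: 7 6-[(1S)-1-hydroxy-3-methylbut-3-en-1-yl]-5-methoxy-2,2-dimethyl-4H-1,3-benzodioxin-4-one, via borate ester 6 (not isolated)
Conditions: (S)-TRIP (5 mol %), 4 Å MS, toluene, −30 °C; then aq. NaHCO3
Reagents that add atoms: none
Why: Chiral-phosphoric-acid-catalysed allylboration (Antilla type) through a closed chair transition state in which the acid binds a boronate oxygen and the formyl hydrogen; the (S)-acid is chosen because the (R)-acid gives R carbinols from aryl aldehydes, so Si-face delivery of the methallyl group should set the S centre.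

Step 4
Reactants: 7 6-[(1S)-1-hydroxy-3-methylbut-3-en-1-yl]-5-methoxy-2,2-dimethyl-4H-1,3-benzodioxin-4-one
Product: 8 5-methoxy-2,2-dimethyl-6-[(1S)-3-methyl-1-{[tri(propan-2-yl)silyl]oxy}but-3-en-1-yl]-4H-1,3-benzodioxin-4-one
Conditions: iPr3SiOTf, 2,6-lutidine, CH2Cl2, 0 °C to rt
Reagents that add atoms: triisopropylsilyl triflate, CC(C)[Si](C(C)C)(C(C)C)OS(=O)(=O)C(F)(F)F
Why: Silylation with a silyl triflate and a hindered base caps the benzylic carbinol without acid, so the stereocentre is untouched and is shielded for the later steps.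

Step 5
Reactants: 8 5-methoxy-2,2-dimethyl-6-[(1S)-3-methyl-1-{[tri(propan-2-yl)silyl]oxy}but-3-en-1-yl]-4H-1,3-benzodioxin-4-one
Product: 9 5-methoxy-2,2-dimethyl-6-[(1S)-3-methyl-1-{[tri(propan-2-yl)silyl]oxy}butyl]-4H-1,3-benzodioxin-4-one
Conditions: H2 (1 atm), 10% Pd/C, EtOAc, rt
Reagents that add atoms: none
Why: Heterogeneous catalytic hydrogenation of the 1,1-disubstituted alkene gives the isobutyl terminus, and the silylated benzylic C–O bond on this electron-poor ring should resist hydrogenolysis in a neutral solvent.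

Step 6
Reactants: 9 5-methoxy-2,2-dimethyl-6-[(1S)-3-methyl-1-{[tri(propan-2-yl)silyl]oxy}butyl]-4H-1,3-benzodioxin-4-one
Product: 10 2-(trimethylsilyl)ethyl 6-hydroxy-2-methoxy-3-[(1S)-3-methyl-1-{[tri(propan-2-yl)silyl]oxy}butyl]benzoate
Conditions: Me3SiCH2CH2OH, NaH, THF, 0 °C to rt; then AcOH
Reagents that add atoms: 2-(trimethylsilyl)ethanol, OCC[Si](C)(C)C
Why: Alkoxide ring opening (transesterification) of the salicylate acetonide, in which Me3SiCH2CH2ONa attacks the lactone carbonyl and the phenoxide leaves with loss of acetone, gives the fluoride-labile ester and frees only the phenol needed for the ether.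

Step 7
Reactants: 11 mesityl oxide (4-methylpent-3-en-2-one, 2 equiv); 12 methyl dimethoxyacetate
Product: 14 1,1-dimethoxy-6-methylhept-5-ene-2,4-dione, via lithium dienolate 13 (not isolated)
Conditions: LiN(iPr)2 (commercial solution, 2 equiv), THF, −78 °C; then 12, −78 to 0 °C; then AcOH
Reagents that add atoms: none
Why: Crossed Claisen condensation, in which kinetic deprotonation of the enone at its acetyl methyl group gives the cross-conjugated enolate that is acylated by the non-enolisable activated ester, driven by deprotonation of the product diketone by the second equivalent of enolate.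

Step 8
Reactants: 14 1,1-dimethoxy-6-methylhept-5-ene-2,4-dione
Product: 15 3-chloro-1,1-dimethoxy-6-methylhept-5-ene-2,4-dione
Conditions: N-chlorosuccinimide (1.0 equiv), CH2Cl2, 0 °C to rt
Reagents that add atoms: N-chlorosuccinimide, O=C1CCC(=O)N1Cl
Why: Electrophilic alpha-chlorination of the enolised 1,3-diketone at its central carbon, which is far faster than attack on the electron-poor enone double bond and releases no HCl that could trigger pyranone formation.

Step 9
Reactants: 10 2-(trimethylsilyl)ethyl 6-hydroxy-2-methoxy-3-[(1S)-3-methyl-1-{[tri(propan-2-yl)silyl]oxy}butyl]benzoate; 15 3-chloro-1,1-dimethoxy-6-methylhept-5-ene-2,4-dione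
Product: 16 2-(trimethylsilyl)ethyl 6-[(1,1-dimethoxy-6-methyl-2,4-dioxohept-5-en-3-yl)oxy]-2-methoxy-3-[(1S)-3-methyl-1-{[tri(propan-2-yl)silyl]oxy}butyl]benzoate
Conditions: Cs2CO3, MeCN, 0 °C (15 added last), then rt; pH 7 phosphate buffer work-up
Reagents that add atoms: none
Why: Williamson-type SN2 O-alkylation of the caesium phenoxide by the 2-chloro-1,3-diketone, the established entry to 2-aryloxy-1,3-diketones, forms the crowded ether bond at an sp3 carbon and so avoids arylating a doubly ortho-substituted phenol.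

Step 10
Reactants: 16 2-(trimethylsilyl)ethyl 6-[(1,1-dimethoxy-6-methyl-2,4-dioxohept-5-en-3-yl)oxy]-2-methoxy-3-[(1S)-3-methyl-1-{[tri(propan-2-yl)silyl]oxy}butyl]benzoate
Product: 19 2-(trimethylsilyl)ethyl 6-[2-(dimethoxymethyl)-6-hydroxy-4-methylphenoxy]-2-methoxy-3-[(1S)-3-methyl-1-{[tri(propan-2-yl)silyl]oxy}butyl]benzoate, via aldol adduct 17 (not isolated), via cyclohexadienone 18 (not isolated)
Conditions: DBU (3 equiv), 4 Å MS, toluene, 80 °C; pH 7 buffer work-up
Reagents that add atoms: none
Why: DBU holds 16 as its 1,3-diketonate, and the minor tautomeric dienolate (deprotonated at a methyl group of the 3-methylbut-2-enoyl unit, C1' protonated) adds through C5' to the C6' ketone, which is activated by its two alpha-methoxy groups, in an intramolecular vinylogous aldol addition that forms C5'–C6' and gives hydroxy cyclohexenone 17. E1cB loss of water through the C1' enolate then gives the cross-conjugated dienone 18, and a proton shift from C5' to oxygen aromatises it to the C2' phenol, which makes the sequence irreversible. The closest known reaction type is the base-mediated aldol cyclisation and aromatisation of beta-polycarbonyl chains to orcinol-type phenols, here with the gamma-carbon of a beta-methyl enone as donor, as in vinylogous aldol condensations of dienolates from 3-methylbut-2-enoyl compounds. Ring B closes in a 6-(enolendo)-exo-trig mode, the only six-membered option because C6' is the sole carbonyl within reach of C5' and the two methyl groups on C4' are equivalent. No stereocentre is formed, since the C1' epimers and enol forms of 16 converge and the protected benzylic centre is remote and not enolisable. The step needs C–C closure to win over oxa-Michael addition of the diketone oxygen to C4', retro-Claisen loss of the dimethoxyacetyl group and intermolecular Michael addition: the first is reversible under base (E1cB reopening), the second lacks a nucleophile with DBU and sieves, and the third is blocked by the beta,beta-dimethyl terminus and the fully substituted C1', while the hindered alkyl ester should not be acylated by the new phenoxide.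

Step 11
Reactants: 19 2-(trimethylsilyl)ethyl 6-[2-(dimethoxymethyl)-6-hydroxy-4-methylphenoxy]-2-methoxy-3-[(1S)-3-methyl-1-{[tri(propan-2-yl)silyl]oxy}butyl]benzoate
Product: 20 2-(trimethylsilyl)ethyl 6-(2-formyl-6-hydroxy-4-methylphenoxy)-2-methoxy-3-[(1S)-3-methyl-1-{[tri(propan-2-yl)silyl]oxy}butyl]benzoate
Conditions: pyridinium p-toluenesulfonate (0.2 equiv), acetone/H2O 10:1, rt
Reagents that add atoms: water, O
Why: Mild acid-catalysed hydrolysis of the aryl dimethyl acetal, run while the silyl ether still caps the benzylic carbinol so that ionisation at the stereocentre is not expected, and under which the silylethyl ester is stable.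

Step 12
Reactants: 20 2-(trimethylsilyl)ethyl 6-(2-formyl-6-hydroxy-4-methylphenoxy)-2-methoxy-3-[(1S)-3-methyl-1-{[tri(propan-2-yl)silyl]oxy}butyl]benzoate
Product: 21 tenellic acid B, 6-(2-formyl-6-hydroxy-4-methylphenoxy)-3-[(1S)-1-hydroxy-3-methylbutyl]-2-methoxybenzoic acid
Conditions: Bu4NF (4 equiv), THF, 0 °C to rt; then cold 0.1 M aq. HCl to pH 3–4
Reagents that add atoms: none
Why: Fluoride-induced cleavage of the triisopropylsilyl ether and fluoride-triggered beta-elimination of the 2-(trimethylsilyl)ethyl ester release the alcohol and the acid in one operation, without acid or base strong enough to disturb the benzylic stereocentre or the aldehyde.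

**Compound list**

1 | 5-hydroxy-2,2-dimethyl-4H-1,3-benzodioxin-4-one | CC1(C)OC(=O)c2c(O)cccc2O1 | starting material
2 | 5-hydroxy-6-(hydroxymethyl)-2,2-dimethyl-4H-1,3-benzodioxin-4-one | CC1(C)OC(=O)c2c(O)c(CO)ccc2O1 | intermediate
3 | 5-hydroxy-2,2-dimethyl-4-oxo-4H-1,3-benzodioxine-6-carbaldehyde | CC1(C)OC(=O)c2c(O)c(C=O)ccc2O1 | intermediate
4 | 5-methoxy-2,2-dimethyl-4-oxo-4H-1,3-benzodioxine-6-carbaldehyde | CC1(C)OC(=O)c2c(OC)c(C=O)ccc2O1 | intermediate
5 | 2-methylallyl pinacol boronate | CC(=C)CB1OC(C)(C)C(C)(C)O1 | starting material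
6 | pinacol borate ester of carbinol 7 (O–B bond at the S carbinol oxygen) | CC1(C)OC(=O)c2c(OC)c([C@@H](OB3OC(C)(C)C(C)(C)O3)CC(C)=C)ccc2O1 | intermediate
7 | 6-[(1S)-1-hydroxy-3-methylbut-3-en-1-yl]-5-methoxy-2,2-dimethyl-4H-1,3-benzodioxin-4-one | CC1(C)OC(=O)c2c(OC)c([C@@H](O)CC(C)=C)ccc2O1 | intermediate
8 | 5-methoxy-2,2-dimethyl-6-[(1S)-3-methyl-1-{[tri(propan-2-yl)silyl]oxy}but-3-en-1-yl]-4H-1,3-benzodioxin-4-one | CC1(C)OC(=O)c2c(OC)c([C@@H](O[Si](C(C)C)(C(C)C)C(C)C)CC(C)=C)ccc2O1 | intermediate
9 | 5-methoxy-2,2-dimethyl-6-[(1S)-3-methyl-1-{[tri(propan-2-yl)silyl]oxy}butyl]-4H-1,3-benzodioxin-4-one | CC1(C)OC(=O)c2c(OC)c([C@@H](O[Si](C(C)C)(C(C)C)C(C)C)CC(C)C)ccc2O1 | intermediate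
10 | 2-(trimethylsilyl)ethyl 6-hydroxy-2-methoxy-3-[(1S)-3-methyl-1-{[tri(propan-2-yl)silyl]oxy}butyl]benzoate | COc1c([C@@H](O[Si](C(C)C)(C(C)C)C(C)C)CC(C)C)ccc(O)c1C(=O)OCC[Si](C)(C)C | intermediate
11 | mesityl oxide (4-methylpent-3-en-2-one) | CC(=O)C=C(C)C | starting material
12 | methyl dimethoxyacetate | COC(OC)C(=O)OC | starting material
13 | lithium 4-methylpenta-1,3-dien-2-olate | [Li+].[O-]C(=C)C=C(C)C | intermediate
14 | 1,1-dimethoxy-6-methylhept-5-ene-2,4-dione | COC(OC)C(=O)CC(=O)C=C(C)C | intermediate
15 | 3-chloro-1,1-dimethoxy-6-methylhept-5-ene-2,4-dione | COC(OC)C(=O)C(Cl)C(=O)C=C(C)C | intermediate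
16 | 2-(trimethylsilyl)ethyl 6-[(1,1-dimethoxy-6-methyl-2,4-dioxohept-5-en-3-yl)oxy]-2-methoxy-3-[(1S)-3-methyl-1-{[tri(propan-2-yl)silyl]oxy}butyl]benzoate (C1' epimers and enol forms) | COc1c([C@@H](O[Si](C(C)C)(C(C)C)C(C)C)CC(C)C)ccc(OC(C(=O)C=C(C)C)C(=O)C(OC)OC)c1C(=O)OCC[Si](C)(C)C | intermediate
17 | 2-(trimethylsilyl)ethyl 6-{[6-(dimethoxymethyl)-6-hydroxy-4-methyl-2-oxocyclohex-3-en-1-yl]oxy}-2-methoxy-3-[(1S)-3-methyl-1-{[tri(propan-2-yl)silyl]oxy}butyl]benzoate (ring B diastereomers) | COc1c([C@@H](O[Si](C(C)C)(C(C)C)C(C)C)CC(C)C)ccc(OC2C(=O)C=C(C)CC2(O)C(OC)OC)c1C(=O)OCC[Si](C)(C)C | intermediate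
18 | 2-(trimethylsilyl)ethyl 6-{[2-(dimethoxymethyl)-4-methyl-6-oxocyclohexa-1,4-dien-1-yl]oxy}-2-methoxy-3-[(1S)-3-methyl-1-{[tri(propan-2-yl)silyl]oxy}butyl]benzoate | COc1c([C@@H](O[Si](C(C)C)(C(C)C)C(C)C)CC(C)C)ccc(OC2=C(C(OC)OC)CC(C)=CC2=O)c1C(=O)OCC[Si](C)(C)C | intermediate
19 | 2-(trimethylsilyl)ethyl 6-[2-(dimethoxymethyl)-6-hydroxy-4-methylphenoxy]-2-methoxy-3-[(1S)-3-methyl-1-{[tri(propan-2-yl)silyl]oxy}butyl]benzoate | COc1c([C@@H](O[Si](C(C)C)(C(C)C)C(C)C)CC(C)C)ccc(Oc2c(O)cc(C)cc2C(OC)OC)c1C(=O)OCC[Si](C)(C)C | intermediate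
20 | 2-(trimethylsilyl)ethyl 6-(2-formyl-6-hydroxy-4-methylphenoxy)-2-methoxy-3-[(1S)-3-methyl-1-{[tri(propan-2-yl)silyl]oxy}butyl]benzoate | COc1c([C@@H](O[Si](C(C)C)(C(C)C)C(C)C)CC(C)C)ccc(Oc2c(O)cc(C)cc2C=O)c1C(=O)OCC[Si](C)(C)C | intermediate
21 | tenellic acid B, 6-(2-formyl-6-hydroxy-4-methylphenoxy)-3-[(1S)-1-hydroxy-3-methylbutyl]-2-methoxybenzoic acid | COc1c([C@@H](O)CC(C)C)ccc(Oc2c(O)cc(C)cc2C=O)c1C(=O)O | target

**Step count and risks**

Total step count: 12.
Longest linear sequence: 10 steps (steps 1–6 and 9–12); the diketone branch (steps 7–8) joins at step 9.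

Steps most likely to fail:

1. Step 10 (ring B closure). The slow gamma-enolisation may lose to deacylation of the activated dimethoxyacetyl group, or the material may stay parked in the oxa-Michael manifold, so that little C–C closure occurs. The fallback sets out from phenol 10 and returns at aldehyde 20, taking ring B from a bought arene instead of folding it. Nucleophilic aromatic substitution of 10 on 3-bromo-2-fluoro-5-methylbenzaldehyde F1 (K2CO3, DMF, 80 °C; the fluoride ortho to the formyl group is displaced) should give the bromo diaryl ether 2-(trimethylsilyl)ethyl 6-(2-bromo-6-formyl-4-methylphenoxy)-2-methoxy-3-[(1S)-3-methyl-1-{[tri(propan-2-yl)silyl]oxy}butyl]benzoate F2. Miyaura borylation (B2pin2, PdCl2(dppf), KOAc, dioxane, 80 °C) should then give the pinacol boronate F3. Oxidation of its C–B bond with N-methylmorpholine N-oxide (THF, 50 °C), which tolerates the aldehyde, should give 20.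

2. Step 9 (ether formation). Chlorine transfer from the chloro diketone to the phenoxide, or base-induced acyl cleavage of the chloro diketone, may outrun substitution at carbon. The fallback sets out from diketone 14 and returns at 16. Regitz diazo transfer (4-acetamidobenzenesulfonyl azide, Et3N, MeCN, rt) should give 3-diazo-1,1-dimethoxy-6-methylhept-5-ene-2,4-dione F4. Rh2(OAc)4-catalysed O–H insertion of its carbenoid into phenol 10 (CH2Cl2, 40 °C) should then give 16 under neutral conditions.

3. Step 3 (methallylboration). Enantiofacial discrimination may be eroded by the ortho-methoxy group and the neighbouring lactone carbonyl, which can compete for the acid. The fallback sets out from aldehyde 4 and returns at 9. Addition of iBuMgBr (THF, −78 °C) should give the racemic carbinol 6-(1-hydroxy-3-methylbutyl)-5-methoxy-2,2-dimethyl-4H-1,3-benzodioxin-4-one F5. Dess–Martin oxidation should give the aryl ketone F6. Corey–Bakshi–Shibata reduction with the (R)-methyl oxazaborolidine and BH3·SMe2 (aryl as the large group) should give the S carbinol F7. Silylation as in step 4 then gives 9, which also makes the hydrogenation unnecessary.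

**Further compounds**

F1 | step 10 | 3-bromo-2-fluoro-5-methylbenzaldehyde | O=Cc1cc(C)cc(Br)c1F
F2 | step 10 | 2-(trimethylsilyl)ethyl 6-(2-bromo-6-formyl-4-methylphenoxy)-2-methoxy-3-[(1S)-3-methyl-1-{[tri(propan-2-yl)silyl]oxy}butyl]benzoate | COc1c([C@@H](O[Si](C(C)C)(C(C)C)C(C)C)CC(C)C)ccc(Oc2c(Br)cc(C)cc2C=O)c1C(=O)OCC[Si](C)(C)C
F3 | step 10 | 2-(trimethylsilyl)ethyl 6-[2-formyl-4-methyl-6-(4,4,5,5-tetramethyl-1,3,2-dioxaborolan-2-yl)phenoxy]-2-methoxy-3-[(1S)-3-methyl-1-{[tri(propan-2-yl)silyl]oxy}butyl]benzoate | COc1c([C@@H](O[Si](C(C)C)(C(C)C)C(C)C)CC(C)C)ccc(Oc2c(B3OC(C)(C)C(C)(C)O3)cc(C)cc2C=O)c1C(=O)OCC[Si](C)(C)C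
F4 | step 9 | 3-diazo-1,1-dimethoxy-6-methylhept-5-ene-2,4-dione | COC(OC)C(=O)C(=[N+]=[N-])C(=O)C=C(C)C
F5 | step 3 | racemic 6-(1-hydroxy-3-methylbutyl)-5-methoxy-2,2-dimethyl-4H-1,3-benzodioxin-4-one | CC1(C)OC(=O)c2c(OC)c(C(O)CC(C)C)ccc2O1
F6 | step 3 | 5-methoxy-2,2-dimethyl-6-(3-methylbutanoyl)-4H-1,3-benzodioxin-4-one | CC1(C)OC(=O)c2c(OC)c(C(=O)CC(C)C)ccc2O1
F7 | step 3 | 6-[(1S)-1-hydroxy-3-methylbutyl]-5-methoxy-2,2-dimethyl-4H-1,3-benzodioxin-4-one | CC1(C)OC(=O)c2c(OC)c([C@@H](O)CC(C)C)ccc2O1
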